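The route rests on disconnecting the O1–C2 bond of ring C in the upper flavanone unit. In a 2H-chromene, C2 is benzylic to the electron-rich catechol ring B and allylic to C3=C4, so it ionises easily. A chiral N-triflylphosphoramide turns a racemic (Z)-triaryl allylic carbinol into one enantiomer of the chromene, closing ring C and setting C2 in one enantioconvergent operation. The precursor comes from a 3-arylcoumarin; its fluoroaryl ring carries a bromine at the future C4a'' as a regiospecific acylation handle. C3 then follows from C2 by anti hydroboration, and fluoride displacement by an enantiopure alkoxide closes the lower flavanone before oxidation and hydrogenolysis.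

Key step: step 10

Remark: double-primed locants refer to the lower flavanone unit; the upper unit of the target is 2,3-cis (2R,3R), and the descriptors at C2 and C3 change in some intermediates only because the CIP priorities change, not the geometry.
Assumption: the (R)-configured phosphoramide is taken to give the (2S)-chromene 17; if the sense of induction proves opposite, its enantiomer is used in the same way.

Step 1
Reactants: 1 5-fluororesorcinol
Product: 2 1,3-bis(benzyloxy)-5-fluorobenzene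
Conditions: BnBr, K2CO3, DMF, rt → 60 °C
Reagents that add atoms: benzyl bromide, BrCc1ccccc1
Why: Williamson ether synthesis on both phenols, the aryl fluoride being inert to carbonate.

Step 2
Reactants: 2 1,3-bis(benzyloxy)-5-fluorobenzene
Product: 4 2-fluoro-4,6-bis(benzyloxy)benzaldehyde, via iminium salt 3 (not isolated)
Conditions: POCl3, DMF, 0 → 70 °C; then H2O
Reagents that add atoms: N,N-dimethylformamide, CN(C)C=O; water, O
Why: Vilsmeier–Haack formylation should go to the position para to one benzyloxy group and ortho to the other (next to fluorine), which is less hindered than the site between the two benzyloxy groups, and the iminium salt is hydrolysed on work-up.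

Step 3
Reactants: 4 2-fluoro-4,6-bis(benzyloxy)benzaldehyde
Product: 5 3-bromo-2-fluoro-4,6-bis(benzyloxy)benzaldehyde
Conditions: NBS, MeCN, 0 °C → rt, dark
Reagents that add atoms: N-bromosuccinimide, O=C1CCC(=O)N1Br
Why: Electrophilic aromatic bromination should take the free position para to the 6-benzyloxy group (between fluorine and the 4-benzyloxy group) rather than the site flanked by two benzyloxy groups, as in the 5-bromination of 2,4-dialkoxybenzaldehydes; this bromine is the later acylation handle and a spectator until step 16.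

Step 4
Reactants: 5 3-bromo-2-fluoro-4,6-bis(benzyloxy)benzaldehyde
Product: 7 2-[3-bromo-2-fluoro-4,6-bis(benzyloxy)phenyl]acetonitrile, via N-(1-tosylvinyl)formamide 6 (not isolated)
Conditions: TosMIC, KOt-Bu, DME, −50 °C; then MeOH, reflux
Reagents that add atoms: 4-toluenesulfonylmethyl isocyanide, Cc1ccc(cc1)S(=O)(=O)C[N+]#[C-]
Why: Van Leusen reductive cyanation: the TosMIC anion adds to the aldehyde at low temperature (which avoids oxazole formation), and methanolysis of the N-formyl enamine with loss of sulfinate gives the one-carbon homologated nitrile.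

Step 5
Reactants: 7 2-[3-bromo-2-fluoro-4,6-bis(benzyloxy)phenyl]acetonitrile
Product: 8 2-[3-bromo-2-fluoro-4,6-bis(benzyloxy)phenyl]acetic acid
Conditions: KOH, EtOH/H2O, reflux; then aq HCl
Reagents that add atoms: potassium hydroxide, [K+].[OH-]; water, O
Why: Alkaline nitrile hydrolysis, to which the unactivated aryl fluoride, aryl bromide and benzyl ethers are inert.

Step 6
Reactants: 9 2,4,6-trihydroxybenzaldehyde
Product: 10 2-hydroxy-4,6-bis(benzyloxy)benzaldehyde
Conditions: BnBr (2 equiv), K2CO3, DMF, 0 °C → rt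
Reagents that add atoms: benzyl bromide, BrCc1ccccc1
Why: Selective Williamson etherification, because the hydroxyl that is hydrogen-bonded to the formyl group is the least nucleophilic and should stay free.

Step 7
Reactants: 8 2-[3-bromo-2-fluoro-4,6-bis(benzyloxy)phenyl]acetic acid; 10 2-hydroxy-4,6-bis(benzyloxy)benzaldehyde
Product: 11 5,7-bis(benzyloxy)-3-[3-bromo-2-fluoro-4,6-bis(benzyloxy)phenyl]-2H-chromen-2-one
Conditions: Ac2O, Et3N, 120 °C
Reagents that add atoms: none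
Why: Perkin (Oglialoro) condensation: the mixed-anhydride enolate of the arylacetic acid condenses with the aldehyde and the cis-cinnamic acid lactonises onto the phenol, which fixes the alkene geometry needed later.

Step 8
Reactants: 11 5,7-bis(benzyloxy)-3-[3-bromo-2-fluoro-4,6-bis(benzyloxy)phenyl]-2H-chromen-2-one
Product: 12 5,7-bis(benzyloxy)-3-[3-bromo-2-fluoro-4,6-bis(benzyloxy)phenyl]-2H-chromen-2-ol (racemic lactol)
Conditions: i-Bu2AlH (1.2 equiv), CH2Cl2, −78 °C
Reagents that add atoms: none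
Why: Partial lactone reduction: the tetrahedral aluminium acetal persists at −78 °C, so reduction should stop at the lactol.

Step 9
Reactants: 12 5,7-bis(benzyloxy)-3-[3-bromo-2-fluoro-4,6-bis(benzyloxy)phenyl]-2H-chromen-2-ol; 13 4-bromo-1,2-bis(benzyloxy)benzene
Product: 16 racemic (Z)-1-[3,4-bis(benzyloxy)phenyl]-2-[3-bromo-2-fluoro-4,6-bis(benzyloxy)phenyl]-3-[2-hydroxy-4,6-bis(benzyloxy)phenyl]prop-2-en-1-ol, via arylmagnesium bromide 14 (not isolated), via ring-opened Z-enal 15 (not isolated)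
Conditions: 13, Mg, THF, reflux; then 12, THF, 0 °C → rt; pH 7 buffer work-up, Et3N-washed silica
Reagents that add atoms: none
Why: Grignard addition: one equivalent deprotonates the lactol, which opens to the Z-enal phenoxide, and a second adds 1,2 to the aldehyde, giving the racemic carbinol with the Z geometry inherited from the coumarin; neutral handling prevents premature racemic cyclisation.

Step 10
Reactants: 16 racemic (Z)-1-[3,4-bis(benzyloxy)phenyl]-2-[3-bromo-2-fluoro-4,6-bis(benzyloxy)phenyl]-3-[2-hydroxy-4,6-bis(benzyloxy)phenyl]prop-2-en-1-ol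
Product: 17 (2S)-5,7-bis(benzyloxy)-2-[3,4-bis(benzyloxy)phenyl]-3-[3-bromo-2-fluoro-4,6-bis(benzyloxy)phenyl]-2H-chromene
Conditions: (R)-3,3'-bis(2,4,6-triisopropylphenyl)-1,1'-binaphthyl-2,2'-diyl N-triflylphosphoramide (10 mol%), toluene, −78 °C; then Et3N, −78 °C
Reagents that add atoms: none
Why: The strong chiral Brønsted acid protonates the carbinol and water leaves, giving an allyl cation delocalised over C2, C4 and the catechol ring (equally a protonated vinylogous ortho-quinone methide) that is held as a contact ion pair with the chiral phosphoramide anion, so both enantiomers of 16 converge on one planar intermediate. The closest known reaction type is the chiral N-triflylphosphoramide-catalysed enantioselective intramolecular allylic substitution of ortho-hydroxyaryl allylic alcohols to 2H-chromenes. Ring C closes by attack of the ring A phenol oxygen on C2, a 6-endo C–O closure onto the allyl terminus that can also be read as an oxa-6π electrocyclisation. The new C2 stereocentre is controlled only by the chiral counter-anion, which covers one face of C2 while hydrogen-bonding the phenol. The step needs enantioface selectivity at C2 and O-alkylation over C-alkylation: the Z alkene keeps the phenol next to C2, the 3,4-bis(benzyloxy)phenyl group allows ionisation at −78 °C where re-ionisation of 17 is slow, and the cold amine quench removes the acid before warming.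

Step 11
Reactants: 17 (2S)-5,7-bis(benzyloxy)-2-[3,4-bis(benzyloxy)phenyl]-3-[3-bromo-2-fluoro-4,6-bis(benzyloxy)phenyl]-2H-chromene
Product: 19 (2R,3S,4S)-5,7-bis(benzyloxy)-2-[3,4-bis(benzyloxy)phenyl]-3-[3-bromo-2-fluoro-4,6-bis(benzyloxy)phenyl]chroman-4-ol (2,3-cis; 3,4-trans), via C4-alkylborane 18 (not isolated)
Conditions: BH3·SMe2, THF, 0 °C → rt; then NaOH, H2O2, H2O, 0 °C → rt
Reagents that add atoms: hydrogen peroxide, OO
Why: Hydroboration–oxidation: BH3 adds syn across C3=C4 with boron at the less substituted C4 and hydrogen at C3 from the face opposite the C2 aryl group, which places the C3 aryl cis to the C2 aryl and the C4 oxygen (retention on oxidation) trans to the C3 aryl, so C3 is set by substrate control from C2.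

Step 12
Reactants: 19 (2R,3S,4S)-5,7-bis(benzyloxy)-2-[3,4-bis(benzyloxy)phenyl]-3-[3-bromo-2-fluoro-4,6-bis(benzyloxy)phenyl]chroman-4-ol
Product: 20 (2R,3R,4S)-5,7-bis(benzyloxy)-2-[3,4-bis(benzyloxy)phenyl]-3-[3-bromo-2-fluoro-4,6-bis(benzyloxy)phenyl]-4-[(tert-butyldimethylsilyl)oxy]chroman
Conditions: TBSOTf, 2,6-lutidine, CH2Cl2, 0 °C
Reagents that add atoms: tert-butyldimethylsilyl trifluoromethanesulfonate, CC(C)(C)[Si](C)(C)OS(=O)(=O)C(F)(F)F
Why: Silyl ether formation under buffered conditions keeps C4 at the alcohol level, so C3 cannot enolise and the C4 oxygen cannot compete for the aryl fluoride while the lower unit is built.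

Step 13
Reactants: 21 4-(benzyloxy)benzaldehyde
Product: 23 (S)-1-[4-(benzyloxy)phenyl]but-3-en-1-ol, via borinate ester 22 (not isolated)
Conditions: (−)-Ipc2BOMe, CH2=CHCH2MgBr, Et2O, 0 °C → rt; then 21, −78 °C; then NaOH, H2O2
Reagents that add atoms: allylmagnesium bromide, C=CC[Mg]Br
Why: Brown asymmetric allylboration: the allylborane made from (−)-Ipc2BOMe (derived from (+)-α-pinene) transfers allyl through a closed chair transition state to one aldehyde face, which sets the (S)-carbinol that becomes C2''.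

Step 14
Reactants: 23 (S)-1-[4-(benzyloxy)phenyl]but-3-en-1-ol
Product: 24 (S)-{1-[4-(benzyloxy)phenyl]but-3-en-1-yloxy}triethylsilane
Conditions: TESCl, imidazole, DMF, rt
Reagents that add atoms: chlorotriethylsilane, CC[Si](Cl)(CC)CC
Why: Silyl ether formation; triethylsilyl is chosen because fluoride removes it well before the tert-butyldimethylsilyl group on the upper unit.

Step 15
Reactants: 24 (S)-{1-[4-(benzyloxy)phenyl]but-3-en-1-yloxy}triethylsilane
Product: 26 (S)-3-[4-(benzyloxy)phenyl]-3-[(triethylsilyl)oxy]propanal, via ozonide 25 (not isolated)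
Conditions: O3, CH2Cl2, −78 °C; then PPh3, −78 °C → rt
Reagents that add atoms: ozone, [O-][O+]=O
Why: Ozonolysis with reductive work-up cleaves the terminal alkene much faster than ozone attacks the arenes at −78 °C and leaves the stereocentre untouched.

Step 16
Reactants: 20 (2R,3R,4S)-5,7-bis(benzyloxy)-2-[3,4-bis(benzyloxy)phenyl]-3-[3-bromo-2-fluoro-4,6-bis(benzyloxy)phenyl]-4-[(tert-butyldimethylsilyl)oxy]chroman; 26 (S)-3-[4-(benzyloxy)phenyl]-3-[(triethylsilyl)oxy]propanal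
Product: 28 1-{3-[(2R,3R,4S)-5,7-bis(benzyloxy)-2-[3,4-bis(benzyloxy)phenyl]-4-[(tert-butyldimethylsilyl)oxy]chroman-3-yl]-2-fluoro-4,6-bis(benzyloxy)phenyl}-3-[4-(benzyloxy)phenyl]-3-[(triethylsilyl)oxy]propan-1-ol (3S; both C1 epimers), via aryllithium 27 (not isolated)
Conditions: n-BuLi, THF, −78 °C; then 26, −78 °C; then H2O
Reagents that add atoms: none
Why: Bromine–lithium exchange at −78 °C is faster than any deprotonation of the benzyl ethers and fixes the nucleophilic site at the future C4a'', and the aryllithium (kept cold to avoid loss of LiF to an aryne) adds 1,2 to the aldehyde; the new carbinol centre is formed without control and is removed by the next oxidation.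

Step 17
Reactants: 28 1-{3-[(2R,3R,4S)-5,7-bis(benzyloxy)-2-[3,4-bis(benzyloxy)phenyl]-4-[(tert-butyldimethylsilyl)oxy]chroman-3-yl]-2-fluoro-4,6-bis(benzyloxy)phenyl}-3-[4-(benzyloxy)phenyl]-3-[(triethylsilyl)oxy]propan-1-ol
Product: 29 (3S)-1-{3-[(2R,3R,4S)-5,7-bis(benzyloxy)-2-[3,4-bis(benzyloxy)phenyl]-4-[(tert-butyldimethylsilyl)oxy]chroman-3-yl]-2-fluoro-4,6-bis(benzyloxy)phenyl}-3-[4-(benzyloxy)phenyl]-3-[(triethylsilyl)oxy]propan-1-one
Conditions: Dess–Martin periodinane, pyridine, CH2Cl2, 0 °C → rt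
Reagents that add atoms: none
Why: Dess–Martin oxidation of the benzylic alcohol under neutral conditions gives the aryl ketone that activates the ortho fluorine, with both silyl ethers left intact.

Step 18
Reactants: 29 (3S)-1-{3-[(2R,3R,4S)-5,7-bis(benzyloxy)-2-[3,4-bis(benzyloxy)phenyl]-4-[(tert-butyldimethylsilyl)oxy]chroman-3-yl]-2-fluoro-4,6-bis(benzyloxy)phenyl}-3-[4-(benzyloxy)phenyl]-3-[(triethylsilyl)oxy]propan-1-one
Product: 32 (2S)-5,7-bis(benzyloxy)-2-[4-(benzyloxy)phenyl]-8-{(2R,3S,4S)-5,7-bis(benzyloxy)-2-[3,4-bis(benzyloxy)phenyl]-4-hydroxychroman-3-yl}chroman-4-one, via β-hydroxy ketone 30 (not isolated), via flavanone silyl ether 31 (not isolated)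
Conditions: Bu4NF (1.1 equiv), THF, −40 → 0 °C; then AcOH, Bu4NF, THF, rt
Reagents that add atoms: none
Why: Fluoride cleaves the triethylsilyl ether first and the liberated C2''-alkoxide displaces the fluoride ortho to the ketone in an intramolecular nucleophilic aromatic substitution (addition–elimination forming the six-membered pyranone, with retention at C2'' because its C–O bond is not broken), the slower-cleaving tert-butyldimethylsilyl group keeping the C4 oxygen masked until the aryl fluoride is gone; acetic acid-buffered fluoride then frees the C4 hydroxyl without exposing the flavanone to base.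

Step 19
Reactants: 32 (2S)-5,7-bis(benzyloxy)-2-[4-(benzyloxy)phenyl]-8-{(2R,3S,4S)-5,7-bis(benzyloxy)-2-[3,4-bis(benzyloxy)phenyl]-4-hydroxychroman-3-yl}chroman-4-one
Product: 33 (2R,3R)-5,7-bis(benzyloxy)-2-[3,4-bis(benzyloxy)phenyl]-3-{(2S)-5,7-bis(benzyloxy)-2-[4-(benzyloxy)phenyl]-4-oxochroman-8-yl}chroman-4-one
Conditions: Dess–Martin periodinane, pyridine, CH2Cl2, 0 °C
Reagents that add atoms: none
Why: Dess–Martin oxidation buffered with pyridine forms the upper C4 ketone without acid or base strong enough to enolise it, so the cis C3 configuration set in step 11 should be kept; the product is handled cold and taken on promptly.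

Step 20
Reactants: 33 (2R,3R)-5,7-bis(benzyloxy)-2-[3,4-bis(benzyloxy)phenyl]-3-{(2S)-5,7-bis(benzyloxy)-2-[4-(benzyloxy)phenyl]-4-oxochroman-8-yl}chroman-4-one
Product: 34 (2R,3R)-2-(3,4-dihydroxyphenyl)-3-[(2S)-5,7-dihydroxy-2-(4-hydroxyphenyl)-4-oxochroman-8-yl]-5,7-dihydroxychroman-4-one (CNP0105436.1)
Conditions: H2 (1 atm), Pd/C, THF/MeOH, rt
Reagents that add atoms: none
Why: Catalytic hydrogenolysis removes all seven benzyl ethers in a neutral medium in which the aryl ketones, the benzylic C2–O1 bonds and the epimerisable cis C3 centre should survive.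

Compound list
1 | 5-fluororesorcinol | Oc1cc(O)cc(F)c1 | starting material
2 | 1,3-bis(benzyloxy)-5-fluorobenzene | Fc1cc(OCc2ccccc2)cc(OCc2ccccc2)c1 | intermediate
3 | N-[2-fluoro-4,6-bis(benzyloxy)benzylidene]-N-methylmethanaminium salt (shown as chloride) | C[N+](C)=Cc1c(F)cc(OCc2ccccc2)cc1OCc1ccccc1.[Cl-] | intermediate
4 | 2-fluoro-4,6-bis(benzyloxy)benzaldehyde | O=Cc1c(F)cc(OCc2ccccc2)cc1OCc1ccccc1 | intermediate
5 | 3-bromo-2-fluoro-4,6-bis(benzyloxy)benzaldehyde | O=Cc1c(F)c(Br)c(OCc2ccccc2)cc1OCc1ccccc1 | intermediate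
6 | N-{2-[3-bromo-2-fluoro-4,6-bis(benzyloxy)phenyl]-1-tosylethenyl}formamide | O=CNC(=Cc1c(F)c(Br)c(OCc2ccccc2)cc1OCc1ccccc1)S(=O)(=O)c1ccc(C)cc1 | intermediate
7 | 2-[3-bromo-2-fluoro-4,6-bis(benzyloxy)phenyl]acetonitrile | N#CCc1c(F)c(Br)c(OCc2ccccc2)cc1OCc1ccccc1 | intermediate
8 | 2-[3-bromo-2-fluoro-4,6-bis(benzyloxy)phenyl]acetic acid | OC(=O)Cc1c(F)c(Br)c(OCc2ccccc2)cc1OCc1ccccc1 | intermediate
9 | 2,4,6-trihydroxybenzaldehyde | O=Cc1c(O)cc(O)cc1O | starting material
10 | 2-hydroxy-4,6-bis(benzyloxy)benzaldehyde | O=Cc1c(O)cc(OCc2ccccc2)cc1OCc1ccccc1 | intermediate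
11 | 5,7-bis(benzyloxy)-3-[3-bromo-2-fluoro-4,6-bis(benzyloxy)phenyl]-2H-chromen-2-one | O=C1Oc2cc(OCc3ccccc3)cc(OCc3ccccc3)c2C=C1c1c(F)c(Br)c(OCc2ccccc2)cc1OCc1ccccc1 | intermediate
12 | 5,7-bis(benzyloxy)-3-[3-bromo-2-fluoro-4,6-bis(benzyloxy)phenyl]-2H-chromen-2-ol (racemic lactol) | OC1Oc2cc(OCc3ccccc3)cc(OCc3ccccc3)c2C=C1c1c(F)c(Br)c(OCc2ccccc2)cc1OCc1ccccc1 | intermediate
13 | 4-bromo-1,2-bis(benzyloxy)benzene | Brc1ccc(OCc2ccccc2)c(OCc2ccccc2)c1 | starting material
14 | 3,4-bis(benzyloxy)phenylmagnesium bromide | Br[Mg]c1ccc(OCc2ccccc2)c(OCc2ccccc2)c1 | intermediate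
15 | (Z)-2-[3-bromo-2-fluoro-4,6-bis(benzyloxy)phenyl]-3-[2-hydroxy-4,6-bis(benzyloxy)phenyl]prop-2-enal (present as its magnesium phenoxide) | O=C/C(c1c(F)c(Br)c(OCc2ccccc2)cc1OCc1ccccc1)=C\c1c(O)cc(OCc2ccccc2)cc1OCc1ccccc1 | intermediate
16 | racemic (Z)-1-[3,4-bis(benzyloxy)phenyl]-2-[3-bromo-2-fluoro-4,6-bis(benzyloxy)phenyl]-3-[2-hydroxy-4,6-bis(benzyloxy)phenyl]prop-2-en-1-ol | OC(c1ccc(OCc2ccccc2)c(OCc2ccccc2)c1)/C(c1c(F)c(Br)c(OCc2ccccc2)cc1OCc1ccccc1)=C\c1c(O)cc(OCc2ccccc2)cc1OCc1ccccc1 | intermediate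
17 | (2S)-5,7-bis(benzyloxy)-2-[3,4-bis(benzyloxy)phenyl]-3-[3-bromo-2-fluoro-4,6-bis(benzyloxy)phenyl]-2H-chromene | Fc1c(Br)c(OCc2ccccc2)cc(OCc2ccccc2)c1C1=Cc2c(OCc3ccccc3)cc(OCc3ccccc3)cc2O[C@H]1c1ccc(OCc2ccccc2)c(OCc2ccccc2)c1 | intermediate
18 | C4-alkylborane from 17 (boron at C4 trans to the C3 aryl; 2,3-cis) | B[C@@H]1c2c(OCc3ccccc3)cc(OCc3ccccc3)cc2O[C@@H](c2ccc(OCc3ccccc3)c(OCc3ccccc3)c2)[C@H]1c1c(F)c(Br)c(OCc2ccccc2)cc1OCc1ccccc1 | intermediate
19 | (2R,3S,4S)-5,7-bis(benzyloxy)-2-[3,4-bis(benzyloxy)phenyl]-3-[3-bromo-2-fluoro-4,6-bis(benzyloxy)phenyl]chroman-4-ol (2,3-cis; 3,4-trans) | O[C@@H]1c2c(OCc3ccccc3)cc(OCc3ccccc3)cc2O[C@@H](c2ccc(OCc3ccccc3)c(OCc3ccccc3)c2)[C@H]1c1c(F)c(Br)c(OCc2ccccc2)cc1OCc1ccccc1 | intermediate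
20 | (2R,3R,4S)-5,7-bis(benzyloxy)-2-[3,4-bis(benzyloxy)phenyl]-3-[3-bromo-2-fluoro-4,6-bis(benzyloxy)phenyl]-4-[(tert-butyldimethylsilyl)oxy]chroman | CC(C)(C)[Si](C)(C)O[C@@H]1c2c(OCc3ccccc3)cc(OCc3ccccc3)cc2O[C@@H](c2ccc(OCc3ccccc3)c(OCc3ccccc3)c2)[C@H]1c1c(F)c(Br)c(OCc2ccccc2)cc1OCc1ccccc1 | intermediate
21 | 4-(benzyloxy)benzaldehyde | O=Cc1ccc(OCc2ccccc2)cc1 | starting material
22 | (S)-1-[4-(benzyloxy)phenyl]but-3-en-1-yl diisopinocampheylborinate | C=CC[C@H](OB([C@@H]1C[C@@H]2C[C@H]([C@H]1C)C2(C)C)[C@@H]1C[C@@H]2C[C@H]([C@H]1C)C2(C)C)c1ccc(OCc2ccccc2)cc1 | intermediate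
23 | (S)-1-[4-(benzyloxy)phenyl]but-3-en-1-ol | C=CC[C@H](O)c1ccc(OCc2ccccc2)cc1 | intermediate
24 | (S)-{1-[4-(benzyloxy)phenyl]but-3-en-1-yloxy}triethylsilane | C=CC[C@H](O[Si](CC)(CC)CC)c1ccc(OCc2ccccc2)cc1 | intermediate
25 | ozonide (1,2,4-trioxolane) of 24 | C1OC(C[C@H](O[Si](CC)(CC)CC)c2ccc(OCc3ccccc3)cc2)OO1 | intermediate
26 | (S)-3-[4-(benzyloxy)phenyl]-3-[(triethylsilyl)oxy]propanal | O=CC[C@H](O[Si](CC)(CC)CC)c1ccc(OCc2ccccc2)cc1 | intermediate
27 | aryllithium from 20 (lithium in place of bromine) | CC(C)(C)[Si](C)(C)O[C@@H]1c2c(OCc3ccccc3)cc(OCc3ccccc3)cc2O[C@@H](c2ccc(OCc3ccccc3)c(OCc3ccccc3)c2)[C@H]1c1c(F)c([Li])c(OCc2ccccc2)cc1OCc1ccccc1 | intermediate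
28 | 1-{3-[(2R,3R,4S)-5,7-bis(benzyloxy)-2-[3,4-bis(benzyloxy)phenyl]-4-[(tert-butyldimethylsilyl)oxy]chroman-3-yl]-2-fluoro-4,6-bis(benzyloxy)phenyl}-3-[4-(benzyloxy)phenyl]-3-[(triethylsilyl)oxy]propan-1-ol (3S; both C1 epimers) | CC(C)(C)[Si](C)(C)O[C@@H]1c2c(OCc3ccccc3)cc(OCc3ccccc3)cc2O[C@@H](c2ccc(OCc3ccccc3)c(OCc3ccccc3)c2)[C@H]1c1c(F)c(C(O)C[C@H](O[Si](CC)(CC)CC)c2ccc(OCc3ccccc3)cc2)c(OCc2ccccc2)cc1OCc1ccccc1 | intermediate
29 | (3S)-1-{3-[(2R,3R,4S)-5,7-bis(benzyloxy)-2-[3,4-bis(benzyloxy)phenyl]-4-[(tert-butyldimethylsilyl)oxy]chroman-3-yl]-2-fluoro-4,6-bis(benzyloxy)phenyl}-3-[4-(benzyloxy)phenyl]-3-[(triethylsilyl)oxy]propan-1-one | CC(C)(C)[Si](C)(C)O[C@@H]1c2c(OCc3ccccc3)cc(OCc3ccccc3)cc2O[C@@H](c2ccc(OCc3ccccc3)c(OCc3ccccc3)c2)[C@H]1c1c(F)c(C(=O)C[C@H](O[Si](CC)(CC)CC)c2ccc(OCc3ccccc3)cc2)c(OCc2ccccc2)cc1OCc1ccccc1 | intermediate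
30 | (3S)-3-hydroxy analogue of 29 (β-hydroxy ketone, formed as its alkoxide) | CC(C)(C)[Si](C)(C)O[C@@H]1c2c(OCc3ccccc3)cc(OCc3ccccc3)cc2O[C@@H](c2ccc(OCc3ccccc3)c(OCc3ccccc3)c2)[C@H]1c1c(F)c(C(=O)C[C@H](O)c2ccc(OCc3ccccc3)cc2)c(OCc2ccccc2)cc1OCc1ccccc1 | intermediate
31 | (2S)-5,7-bis(benzyloxy)-2-[4-(benzyloxy)phenyl]-8-{(2R,3R,4S)-5,7-bis(benzyloxy)-2-[3,4-bis(benzyloxy)phenyl]-4-[(tert-butyldimethylsilyl)oxy]chroman-3-yl}chroman-4-one | O=C1C[C@@H](c2ccc(OCc3ccccc3)cc2)Oc2c1c(OCc1ccccc1)cc(OCc1ccccc1)c2[C@H]1[C@H](O[Si](C)(C)C(C)(C)C)c2c(OCc3ccccc3)cc(OCc3ccccc3)cc2O[C@H]1c1ccc(OCc2ccccc2)c(OCc2ccccc2)c1 | intermediate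
32 | (2S)-5,7-bis(benzyloxy)-2-[4-(benzyloxy)phenyl]-8-{(2R,3S,4S)-5,7-bis(benzyloxy)-2-[3,4-bis(benzyloxy)phenyl]-4-hydroxychroman-3-yl}chroman-4-one | O=C1C[C@@H](c2ccc(OCc3ccccc3)cc2)Oc2c1c(OCc1ccccc1)cc(OCc1ccccc1)c2[C@H]1[C@H](O)c2c(OCc3ccccc3)cc(OCc3ccccc3)cc2O[C@H]1c1ccc(OCc2ccccc2)c(OCc2ccccc2)c1 | intermediate
33 | (2R,3R)-5,7-bis(benzyloxy)-2-[3,4-bis(benzyloxy)phenyl]-3-{(2S)-5,7-bis(benzyloxy)-2-[4-(benzyloxy)phenyl]-4-oxochroman-8-yl}chroman-4-one | O=C1C[C@@H](c2ccc(OCc3ccccc3)cc2)Oc2c1c(OCc1ccccc1)cc(OCc1ccccc1)c2[C@H]1C(=O)c2c(OCc3ccccc3)cc(OCc3ccccc3)cc2O[C@H]1c1ccc(OCc2ccccc2)c(OCc2ccccc2)c1 | intermediate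
34 | (2R,3R)-2-(3,4-dihydroxyphenyl)-3-[(2S)-5,7-dihydroxy-2-(4-hydroxyphenyl)-4-oxochroman-8-yl]-5,7-dihydroxychroman-4-one (CNP0105436.1) | O=C1C[C@@H](c2ccc(O)cc2)Oc2c1c(O)cc(O)c2[C@H]1C(=O)c2c(O)cc(O)cc2O[C@H]1c1ccc(O)c(O)c1 | target

Total step count: 20.
Longest linear sequence: 16 steps (steps 1–5, 7–12 and 16–20, from 5-fluororesorcinol).

Steps most likely to fail

Step 10. The ion pair may discriminate the two faces of C2 incompletely, or the electron-rich chromene may lose enantiopurity by acid-catalysed re-ionisation and ring opening before the quench. The fallback sets out from 16 and comes back at 17. Compound 16 is cyclised with a catalytic achiral acid (pyridinium p-toluenesulfonate, CH2Cl2, 0 °C) to racemic 5,7-bis(benzyloxy)-2-[3,4-bis(benzyloxy)phenyl]-3-[3-bromo-2-fluoro-4,6-bis(benzyloxy)phenyl]-2H-chromene F1. This is resolved by preparative chromatography on a chiral stationary phase (amylose tris(3,5-dimethylphenylcarbamate), supercritical CO2/alcohol), and the (2S) enantiomer is carried on as 17.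

Step 18. The β-alkoxide may fragment by retro-aldol cleavage or eliminate to the chalcone faster than it displaces the hindered fluoride, and base-induced opening of the new pyranone may scramble C2''. The fallback sets out from 20 and comes back at 31, which is then desilylated with buffered fluoride as in the second stage of step 18.
- Bromine–lithium exchange on 20 (n-BuLi, THF, −78 °C) and trapping with N-methoxy-N-methylacetamide should give the methyl ketone 1-{3-[(2R,3R,4S)-5,7-bis(benzyloxy)-2-[3,4-bis(benzyloxy)phenyl]-4-[(tert-butyldimethylsilyl)oxy]chroman-3-yl]-2-fluoro-4,6-bis(benzyloxy)phenyl}ethan-1-one F2.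
- Claisen formylation with ethyl formate and NaH, then heating in DMF, should close the pyranone by enolate-oxygen displacement of fluoride to 5,7-bis(benzyloxy)-8-{(2R,3R,4S)-5,7-bis(benzyloxy)-2-[3,4-bis(benzyloxy)phenyl]-4-[(tert-butyldimethylsilyl)oxy]chroman-3-yl}-4H-chromen-4-one F3. No retro-aldol pathway exists here.
- Catalytic asymmetric 1,4-addition of 4-(benzyloxy)phenylboronic acid then sets C2'' under catalyst control. The catalyst is Pd(OCOCF3)2 with the enantiomer of 4-tert-butyl-2-(pyridin-2-yl)-4,5-dihydrooxazole that delivers the 2''S product, or [Rh(OH)(cod)]2 with a chiral diene.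

Step 11. Borane may add slowly to the hindered trisubstituted C3=C4 bond, which carries a 2,6-disubstituted aryl group, and the facial or positional selectivity may be incomplete. The fallback sets out from 17 and comes back at 19. Homogeneous hydrogenation with [Ir(cod)(PCy3)(py)]PF6 under H2 in CH2Cl2 delivers both hydrogens syn from the face opposite the C2 aryl, with benzyl ethers and the C–Br bond untouched. It should give (2R,3R)-5,7-bis(benzyloxy)-2-[3,4-bis(benzyloxy)phenyl]-3-[3-bromo-2-fluoro-4,6-bis(benzyloxy)phenyl]chroman F4, which is 2,3-cis. Benzylic oxidation at C4 with DDQ in wet CH2Cl2 then follows: hydride is abstracted at the position activated by the ring A benzyloxy groups, and water is expected to add anti to the C3 aryl, giving alcohol 19.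

Further compounds
F1 | step 10 | racemic 5,7-bis(benzyloxy)-2-[3,4-bis(benzyloxy)phenyl]-3-[3-bromo-2-fluoro-4,6-bis(benzyloxy)phenyl]-2H-chromene | Fc1c(Br)c(OCc2ccccc2)cc(OCc2ccccc2)c1C1=Cc2c(OCc3ccccc3)cc(OCc3ccccc3)cc2OC1c1ccc(OCc2ccccc2)c(OCc2ccccc2)c1
F2 | step 18 | 1-{3-[(2R,3R,4S)-5,7-bis(benzyloxy)-2-[3,4-bis(benzyloxy)phenyl]-4-[(tert-butyldimethylsilyl)oxy]chroman-3-yl]-2-fluoro-4,6-bis(benzyloxy)phenyl}ethan-1-one | CC(C)(C)[Si](C)(C)O[C@@H]1c2c(OCc3ccccc3)cc(OCc3ccccc3)cc2O[C@@H](c2ccc(OCc3ccccc3)c(OCc3ccccc3)c2)[C@H]1c1c(F)c(C(C)=O)c(OCc2ccccc2)cc1OCc1ccccc1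
F3 | step 18 | 5,7-bis(benzyloxy)-8-{(2R,3R,4S)-5,7-bis(benzyloxy)-2-[3,4-bis(benzyloxy)phenyl]-4-[(tert-butyldimethylsilyl)oxy]chroman-3-yl}-4H-chromen-4-one | O=C1C=COc2c1c(OCc1ccccc1)cc(OCc1ccccc1)c2[C@H]1[C@H](O[Si](C)(C)C(C)(C)C)c2c(OCc3ccccc3)cc(OCc3ccccc3)cc2O[C@H]1c1ccc(OCc2ccccc2)c(OCc2ccccc2)c1
F4 | step 11 | (2R,3R)-5,7-bis(benzyloxy)-2-[3,4-bis(benzyloxy)phenyl]-3-[3-bromo-2-fluoro-4,6-bis(benzyloxy)phenyl]chroman (2,3-cis) | C1c2c(OCc3ccccc3)cc(OCc3ccccc3)cc2O[C@@H](c2ccc(OCc3ccccc3)c(OCc3ccccc3)c2)[C@H]1c1c(F)c(Br)c(OCc2ccccc2)cc1OCc1ccccc1
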